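## Structural features

The target is a biflavonoid. A (2S)-flavanone of the eriodictyol type (phloroglucinol ring A, dihydropyranone ring C, catechol ring B) is bonded through C5' of ring B to C8'' of an apigenin unit, which consists of phloroglucinol ring D fused to 4-pyranone ring E, with the 4-hydroxyphenyl ring F on C2''. C2 of ring C is the only stereocentre and has no stereogenic neighbour. The C5'–C8'' axis is flanked by the C4' hydroxyl, the C7'' hydroxyl, C8a''–O1'' and one hydrogen (C6'), and it carries no descriptor. C2 is the fragile point: it is benzylic, β to the C4 ketone and para to the C4' hydroxyl, so ring C opens reversibly to the chalcone in base and in hot acid and the configuration is lost. Other liabilities are the seven phenols, the air-sensitive catechol, and the drift of a 5-hydroxy-8-arylflavone to its 6-aryl isomer when ring E is opened and reclosed in hot mineral acid (Wessely–Moser rearrangement). The real difficulty is a bond between two electron-rich rings that is flanked by oxygen on three sides, together with the need to tell the C8a'' oxygen from the C5'' and C7'' oxygens so that ring E closes on the correct side of ring D. Ring B offers the handle: C3' (oxygen), C4' (oxygen) and C5' (C8'') are contiguous, so an aryne across C4' and C5' has the C3' oxygen directly beside it and is polarised to take a carbon nucleophile at C5' and then an oxygen electrophile at C4'.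

## Logic of the disconnections

**28 from 27.** The seven phenolic O–H bonds are traced back to O–benzyl bonds. Benzyl is chosen because it leaves under neutral hydrogenolysis, the only regime in which C2 next to a free C4' phenol is not at risk. Nothing is simplified in the skeleton. The forward step must remove seven ethers without touching C2''=C3'' or the benzylic C2–O1 bond.

**27 from 25 (through 26).** The O1–C2 bond of ring C is cut and an ester is added back on C3. This removes the only stereocentre and turns ring C into an open, doubly activated alkene. The forward closure must deliver O1 to one face of C2 from an E/Z mixture, and the ester must then leave without opening ring C again.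

**25 from 20 and 24.** The C2=C3 double bond is cut. This is the most convergent cut of the molecule, because it separates ring A from everything else. It requires an unhindered aldehyde on C1' and a condensation mild enough not to close ring C racemically.

**24 from 22, 22 from 21.** The C3–ester bond and two O–benzyl bonds are cut, which leads to a commercial ketone. The acylation must occur on carbon next to a free phenol. The benzylation must spare the one hydroxyl that is hydrogen-bonded to the ketone.

**20 from 19, 19 from 18.** Five O–benzyl bonds are traced to O–H and then to O–methyl. Benzyl ethers do not tolerate the alkyllithium steps, and methyl ethers cannot be removed once C2 exists, so the exchange is placed at the last achiral intermediate. The demethylation must spare the aldehyde and must not open ring E.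

**18 from 16 (through 17).** The O1''–C2'' bond of ring E is cut, and the C8a'' oxygen and the aldehyde are re-masked. One acid treatment then does three jobs in the forward sense. Only the C8a'' oxygen may become free, which holds because the C5'' oxygen stays methylated, so the 6-aryl isomer cannot form.

**16 from 11 and 14; 14 from 12.** The C4a''–C4'' bond is cut, with ring D as the aryl anion and all of C4'', C3'', C2'' and ring F as one acyl cation equivalent. A Friedel–Crafts acetylation directed by a free phenol was rejected. Any acid that frees the C8a'' oxygen or drives the acylation also frees the aldehyde while ring D is still a phloroglucinol-type nucleophile, and that pair condenses (the reaction behind the vanillin colour test). The metalation route stays basic until ring D carries its deactivating carbonyl. It requires site-selective lithiation at C4a''.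

**11 from 10.** One O–methyl bond is cut. The cap is needed because the free C4' hydroxyl is acidic and, being para to C1', makes the acetal labile.

**10 from 2 and 4 (through 5 to 9).** The C5'–C8'' and C4'–O bonds are cut together, which is the key simplification: two one-step arenes replace a tri-ortho-substituted, fully oxygenated biaryl. Several design points matter.
- In 4, the carbon that must be metalated is the one between the methoxy and the methoxymethoxy group. This is C4 when the two methoxy groups are numbered C1 and C3, not C2, which lies between the two methoxy groups. Only this site places the marked oxygen ortho to the new bond.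
- The aldehyde mask in 2 is a six-membered acetal, not a dioxolane.
- The nucleophile 5 is made beforehand and kept in excess.
- The base for 2 is an alkyllithium, so that no amine can add to 7.

**2 from 1; 4 from 3.** An acetal and an ether are removed, which leads to commercial compounds.

## Other disconnections considered

**Alternative 1:** The cut is C4a''–C5'' inside ring D, so that ring D is grown onto a finished ring E. The precursor would be tert-butyl 4-(5-bromo-2,3-dibenzyloxyphenyl)-4-[6-(4-benzyloxyphenyl)-4-oxo-4H-pyran-2-yl]-3-oxobutanoate A1, in which the future C8'' is an sp3 methine. On heating, loss of the tert-butoxy group should create a ketene function at C5''. Enolisation of the C7'' carbonyl toward C8'' would then set up the conjugated array C5''=C6''–C7''=C8''–C8a''=C4a''. A six-electron electrocyclisation and tautomerisation would give the flavone A2.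
- *In favour:* the ring B to C8'' bond is made before any biaryl hindrance exists. The 8-aryl/6-aryl question cannot arise because O1'' already sits on C8a''. Benzyl ethers are present from the start, so no ether exchange is needed. On these three points it is better than the chosen plan, and its neutral pericyclic mechanism is at least as gentle as organolithium chemistry.
- *Against:* A1 is a doubly activated methine that needs a long linear preparation. The ring closure must use a double bond of a 4-pyranone that is stabilised as a vinylogous ester, for which analogy is thin. The ketene function can also be recaptured or dimerise.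
- *Further work after A2:* A2 carries bromine where C2 must be attached, so two phenols must be protected and a formylation must be run beside the flavone carbonyl.
- *Step economy:* it should be clearly longer than a plan in which two one-step arenes give both bonds at once.

**Alternative 2:** The cut is O1–C2 of ring C. The E/Z alkylidene β-keto ester A3 would close under a quinine- or quinidine-derived bifunctional thiourea of the sense that gives A4. The thiourea holds the two carbonyl groups and the quinuclidine nitrogen activates the ring A phenol. Both alkene isomers should funnel into the (2S)-flavanone-3-carboxylate A4, whose C3 epimers do not matter.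
- *In favour:* it addresses the only stereocentre catalytically and late. Since MOM ethers and the tert-butyl ester are all acid-labile, one acid treatment might finish the synthesis, which would be up to one operation shorter than the benzyl endgame chosen here and so better on that count.
- *Against:* as the leading cut it leaves the hindered C5'–C8'' bond and the differentiation of the ring D oxygens entirely unsolved. The hot acid needed for decarboxylation would also release seven formaldehyde equivalents next to three phloroglucinol-type rings.
- *Comparison:* this cut complements the aryne plan rather than competing with it. The chosen route closes ring C by the same reaction type in step 13, so the two are equal on stereocontrol and mechanism. The difference is that the chosen plan also supplies the biaryl, separates decarboxylation from deprotection, and ends under neutral conditions.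

**Alternative 3:** The cuts are C8''–C8a'' and C6''–C7'', so ring D is built by a Danheiser benzannulation. Heating the ring B siloxyalkyne A5 with 3-benzyloxycyclobut-2-enone A6 should proceed in four stages: four-electron opening of the cyclobutenone to a ketene function, [2+2] addition of the nucleophilic aryl-bearing alkyne carbon to the ketene carbon, a second ring opening, and six-electron closure. The product is the phenol A7.
- *In favour:* the three ring D oxygens emerge fully differentiated, with only the C8a'' oxygen free. This is a finer differentiation than in the chosen plan and is better on that point. The conditions are neutral and spare the acetal, and benzyl ethers are in place from the start, which saves the ether exchange.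
- *Against:* A5 is hydrolytically sensitive and needs several steps from a ring B ester or alkyne. A6 must itself be prepared, and as a vinylogous ester it should open less readily than simple cyclobutenones. The bond-forming alkyne carbon also carries an aryl group with an ortho benzyloxy substituent.
- *Further work after A7:* the C4a'' acylation must still be done beside an acid-labile acetal, and the silyl ether must be exchanged.
- *Comparison:* structurally both plans reach the same kind of biaryl phenol. Step counts should be similar or less favourable for the benzannulation, because its two components cost more steps than 2 and 4.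

Key step: step 3

Assumption: the C5'–C8'' axis, with three small ortho substituents and one ortho hydrogen, is taken to rotate freely at room temperature (the target has no axial descriptor), and the thiourea pseudo-enantiomer (quinine- or quinidine-derived) is chosen to deliver (2S).

## Steps

Step 1
Reactants: 1 3-fluoro-5-methoxybenzaldehyde
Product: 2 2-(3-fluoro-5-methoxyphenyl)-5,5-dimethyl-1,3-dioxane
Conditions: 2,2-dimethylpropane-1,3-diol (1.2 equiv), TsOH·H2O (cat.), toluene, reflux, Dean–Stark
Reagents that add atoms: 2,2-dimethylpropane-1,3-diol, CC(C)(CO)CO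
Why: Acid-catalysed acetalisation driven by azeotropic removal of water. The six-membered neopentyl acetal is preferred to a dioxolane because a 2-aryl-1,3-dioxolane that loses its acetal proton to an alkyllithium fragments to benzoate and ethene, a cycloreversion closed to the dioxane. Its bulk also shields the two ring positions beside C1' in step 3.

Step 2
Reactants: 3 3,5-dimethoxyphenol
Product: 4 1,3-dimethoxy-5-(methoxymethoxy)benzene
Conditions: NaH, MOMCl, THF/DMF, 0 °C → rt
Reagents that add atoms: chloromethyl methyl ether, COCCl
Why: Williamson etherification of the sodium phenoxide. The MOM ether marks the oxygen that becomes O1'' and is the strongest lithium-directing group of ring D in steps 3 and 6.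

Step 3
Reactants: 2 2-(3-fluoro-5-methoxyphenyl)-5,5-dimethyl-1,3-dioxane; 4 1,3-dimethoxy-5-(methoxymethoxy)benzene
Product: 10 2-[3-(2,4-dimethoxy-6-(methoxymethoxy)phenyl)-4-hydroxy-5-methoxyphenyl]-5,5-dimethyl-1,3-dioxane, via ring D aryllithium 5 (not isolated), via lithiated fluoroarene 6 (not isolated), via ring B aryne 7 (not isolated), via C4'-lithiated biaryl 8 (not isolated), via dimethyl boronate 9 (not isolated)
Conditions: 4 (2.5 equiv), n-BuLi (2.5 equiv), THF, 0 °C, 1 h; separately 2, s-BuLi (1.05 equiv), THF, −78 °C, 1 h; cold 6 added by cannula over 1 h to 5 at −25 °C, then 1 h; B(OCH3)3 (6 equiv), −78 °C → rt; 30% aq. H2O2, 0 °C → rt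
Reagents that add atoms: hydrogen peroxide, OO (the C4' oxygen); trimethyl borate, COB(OC)OC (boron and methoxy groups of 9 only); n-butyllithium, [Li]CCCC, and sec-butyllithium, [Li]C(C)CC (lithium of 5, 6 and 8 only)
Why: s-BuLi removes the proton of 2 between F and OCH3 (C4'), the most acidic ring position, and 6 persists at −78 °C; an alkyllithium rather than a lithium amide is used so that no amine is present to add to the aryne. When 6 runs slowly into excess 5 at −25 °C it loses LiF, so 7 is formed at low concentration in a large excess of the intended nucleophile, which suppresses capture by 6 or 8. The C3' methoxy group distorts and polarises the C4'–C5' triple bond, so 5 bonds to the remote carbon C5' and the charge develops on C4' beside the electron-withdrawing oxygen, where lithium is chelated by the C3' methoxy group and by a ring D ether oxygen. The di-ortho-substituted nucleophile meets little hindrance because C5' of the aryne has only C6'–H beside it. 8 is taken up by the small electrophile B(OCH3)3, and 9 is oxidised by H2O2 in the alkoxide-basic mixture with aryl migration from boron to oxygen, conditions that leave the acetal and the MOM ether intact. The closest known reaction type is the addition of hindered aryllithium or arylmagnesium reagents to arynes followed by electrophilic trapping of the 2-metalated biaryl, as used for dialkylbiarylphosphines, and borylation–oxidation of an aryllithium is routine. No ring is closed and no stereocentre is formed. The step needs site-selective metalation of both partners (F/OCH3 flanking in 2; OCH3/OMOM flanking with MOM chelation at C4 of 4) and regioselective aryne capture, which the C3' methoxy group secures.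

Step 4
Reactants: 10 2-[3-(2,4-dimethoxy-6-(methoxymethoxy)phenyl)-4-hydroxy-5-methoxyphenyl]-5,5-dimethyl-1,3-dioxane
Product: 11 2-[3-(2,4-dimethoxy-6-(methoxymethoxy)phenyl)-4,5-dimethoxyphenyl]-5,5-dimethyl-1,3-dioxane
Conditions: MeI, K2CO3, DMF, rt
Reagents that add atoms: iodomethane, CI
Why: Williamson methylation of the C4' phenol. It removes the acidic proton before the second metalation and ends the para-hydroxy activation that makes the acetal of 10 labile. It costs nothing later because all methyl ethers are cleaved together in step 8.

Step 5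
Reactants: 12 1-ethynyl-4-methoxybenzene
Product: 14 N-methoxy-3-(4-methoxyphenyl)-N-methylprop-2-ynamide, via lithium acetylide 13 (not isolated)
Conditions: n-BuLi, THF, −78 °C; ClC(O)N(CH3)OCH3, −78 °C → 0 °C
Reagents that add atoms: N-methoxy-N-methylcarbamoyl chloride, CON(C)C(=O)Cl; n-butyllithium, [Li]CCCC (lithium of 13 only)
Why: Acylation of a lithium acetylide with a carbamoyl chloride gives the alkynyl Weinreb amide in one step. The amide has no α-hydrogen, so the hindered aryllithium of step 6 cannot enolise it.

Step 6
Reactants: 11 2-[3-(2,4-dimethoxy-6-(methoxymethoxy)phenyl)-4,5-dimethoxyphenyl]-5,5-dimethyl-1,3-dioxane; 14 N-methoxy-3-(4-methoxyphenyl)-N-methylprop-2-ynamide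
Product: 16 1-{3-[5-(5,5-dimethyl-1,3-dioxan-2-yl)-2,3-dimethoxyphenyl]-4,6-dimethoxy-2-(methoxymethoxy)phenyl}-3-(4-methoxyphenyl)prop-2-yn-1-one, via C4a''-lithiated biaryl 15 (not isolated)
Conditions: n-BuLi (1.2 equiv), THF, 0 °C, 1 h; 14 (1.3 equiv), −78 °C → −20 °C; AcOH in THF, −78 °C
Reagents that add atoms: n-butyllithium, [Li]CCCC (lithium of 15 only; 16 holds only atoms of 11 and 14)
Why: Directed ortho-metalation followed by Weinreb ketone synthesis. C4a''–H lies between OMOM and the C5'' methoxy group, and the MOM chain, pushed by ring B toward C4a'', can still deliver lithium through its outer oxygen, whereas the buttressed C7'' and C3' methoxy groups turn their lone pairs away from C6''–H and C2'–H. The chelated tetrahedral adduct prevents over-addition, and the cold AcOH quench keeps the released hydroxylamine protonated so that it does not add to the ynone.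

Step 7
Reactants: 16 1-{3-[5-(5,5-dimethyl-1,3-dioxan-2-yl)-2,3-dimethoxyphenyl]-4,6-dimethoxy-2-(methoxymethoxy)phenyl}-3-(4-methoxyphenyl)prop-2-yn-1-one
Product: 18 3-[5,7-dimethoxy-2-(4-methoxyphenyl)-4-oxo-4H-chromen-8-yl]-4,5-dimethoxybenzaldehyde, via hydroxy ynone aldehyde 17 (not isolated)
Conditions: 6 M aq. HCl, THF/MeOH, 50 °C
Reagents that add atoms: water, O (the aldehyde oxygen)
Why: One acid treatment cleaves the MOM ether (activated by the ortho carbonyl) and the acetal, and the freed C8a'' phenol adds to the protonated ynone at the anisyl-stabilised β-carbon, the known acid-promoted 6-endo-dig closure of o-hydroxyaryl ynones to flavones; solvent or HCl adducts of the ynone funnel to the same product. Only the C8a'' oxygen is free, so only the 8-aryl isomer can form. The aldehyde appears only after ring D has been deactivated by its carbonyl group.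

Step 8
Reactants: 18 3-[5,7-dimethoxy-2-(4-methoxyphenyl)-4-oxo-4H-chromen-8-yl]-4,5-dimethoxybenzaldehyde
Product: 19 3-[5,7-dihydroxy-2-(4-hydroxyphenyl)-4-oxo-4H-chromen-8-yl]-4,5-dihydroxybenzaldehyde
Conditions: BBr3 (12 equiv), CH2Cl2, −78 °C → rt; MeOH, then H2O
Reagents that add atoms: none
Why: Lewis-acid cleavage of five aryl methyl ethers, placed before the stereocentre exists. In CH2Cl2 at or below room temperature ring E is not opened, so no Wessely–Moser drift to the 6-aryl isomer is expected. Any bromide adduct of the electron-rich aldehyde reverts on aqueous work-up.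

Step 9
Reactants: 19 3-[5,7-dihydroxy-2-(4-hydroxyphenyl)-4-oxo-4H-chromen-8-yl]-4,5-dihydroxybenzaldehyde
Product: 20 3-{5,7-bis(benzyloxy)-2-[4-(benzyloxy)phenyl]-4-oxo-4H-chromen-8-yl}-4,5-bis(benzyloxy)benzaldehyde
Conditions: BnBr (7 equiv), Cs2CO3, DMF, 60 °C, argon
Reagents that add atoms: benzyl bromide, BrCc1ccccc1
Why: Williamson benzylation of all five phenols. Cs2CO3 and gentle heating are chosen so that the chelated C5'' hydroxyl also reacts, and the inert atmosphere protects the catecholate.

Step 10
Reactants: 21 1-(2,4,6-trihydroxyphenyl)ethan-1-one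
Product: 22 1-[2,4-bis(benzyloxy)-6-hydroxyphenyl]ethan-1-one
Conditions: BnBr (2.1 equiv), K2CO3, DMF, rt → 40 °C
Reagents that add atoms: benzyl bromide, BrCc1ccccc1
Why: Selective Williamson benzylation. After two alkylations the remaining ortho hydroxyl is held in a hydrogen bond to the ketone and is the least reactive, so it stays free as the future O1.

Step 11
Reactants: 22 1-[2,4-bis(benzyloxy)-6-hydroxyphenyl]ethan-1-one
Product: 24 tert-butyl 3-[2,4-bis(benzyloxy)-6-hydroxyphenyl]-3-oxopropanoate, via dilithium phenoxide enolate 23 (not isolated)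
Conditions: LiN(SiMe3)2 (3.3 equiv), THF, −78 °C; Boc2O (1.1 equiv), −78 °C → 0 °C; AcOH
Reagents that add atoms: di-tert-butyl dicarbonate, CC(C)(C)OC(=O)OC(=O)OC(C)(C)C; lithium bis(trimethylsilyl)amide, [Li]N([Si](C)(C)C)[Si](C)(C)C (lithium of 23 only)
Why: Claisen-type C-alkoxycarbonylation of the phenoxide–enolate dianion, the ester counterpart of the C-aroylation of polylithiated o-hydroxyacetophenones; the third equivalent of base takes up the acidic product. A Boc group that lands on the phenoxide can move to the enolate carbon in the Baker–Venkataraman manner, so both paths converge. The tert-butyl ester resists lactonisation to the 4-hydroxycoumarin.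

Step 12
Reactants: 20 3-{5,7-bis(benzyloxy)-2-[4-(benzyloxy)phenyl]-4-oxo-4H-chromen-8-yl}-4,5-bis(benzyloxy)benzaldehyde; 24 tert-butyl 3-[2,4-bis(benzyloxy)-6-hydroxyphenyl]-3-oxopropanoate
Product: 25 tert-butyl 2-[2,4-bis(benzyloxy)-6-hydroxybenzoyl]-3-(3-{5,7-bis(benzyloxy)-2-[4-(benzyloxy)phenyl]-4-oxo-4H-chromen-8-yl}-4,5-bis(benzyloxy)phenyl)prop-2-enoate (E/Z mixture)
Conditions: piperidine (20 mol%), AcOH (20 mol%), 4 Å MS, toluene, rt
Reagents that add atoms: none
Why: Knoevenagel condensation; the aldehyde has hydrogen at both ortho positions and is unhindered. The E/Z mixture is acceptable because step 13 is stereoconvergent. Room temperature and the buffered amine limit premature racemic ring closure.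

Step 13
Reactants: 25 tert-butyl 2-[2,4-bis(benzyloxy)-6-hydroxybenzoyl]-3-(3-{5,7-bis(benzyloxy)-2-[4-(benzyloxy)phenyl]-4-oxo-4H-chromen-8-yl}-4,5-bis(benzyloxy)phenyl)prop-2-enoate (E/Z mixture)
Product: 27 (2S)-5,7-bis(benzyloxy)-2-(3-{5,7-bis(benzyloxy)-2-[4-(benzyloxy)phenyl]-4-oxo-4H-chromen-8-yl}-4,5-bis(benzyloxy)phenyl)-2,3-dihydro-4H-chromen-4-one, via tert-butyl flavanone-3-carboxylate 26 (not isolated)
Conditions: [3,5-bis(trifluoromethyl)phenyl]thiourea of 9-amino-9-deoxyepiquinine or 9-amino-9-deoxyepiquinidine (10 mol%, pseudo-enantiomer chosen for 2S), toluene, −25 °C; then TsOH·H2O, 80 °C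
Reagents that add atoms: none
Why: Bifunctional-thiourea-catalysed intramolecular oxa-Michael addition to an alkylidene β-keto ester, followed in the same flask by acid-induced loss of isobutene and CO2, a known flavanone synthesis. The thiourea binds the two carbonyl groups and the quinuclidine nitrogen activates the ring A phenol, so O1 reaches one face of C2 of either alkene isomer and sets (2S), while C3 is stereolabile and ends as CH2. Benzyl ethers, unlike acetal-type ethers, tolerate the TsOH phase.

Step 14
Reactants: 27 (2S)-5,7-bis(benzyloxy)-2-(3-{5,7-bis(benzyloxy)-2-[4-(benzyloxy)phenyl]-4-oxo-4H-chromen-8-yl}-4,5-bis(benzyloxy)phenyl)-2,3-dihydro-4H-chromen-4-one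
Product: 28 (2S)-2-{3-[5,7-dihydroxy-2-(4-hydroxyphenyl)-4-oxo-4H-chromen-8-yl]-4,5-dihydroxyphenyl}-5,7-dihydroxy-2,3-dihydro-4H-chromen-4-one (CNP0204144.1)
Conditions: H2 (1 atm), 10% Pd/C, THF/MeOH, rt
Reagents that add atoms: none
Why: Hydrogenolysis of seven aryl benzyl ethers under neutral conditions, which neither open ring C nor epimerise C2. The reaction is stopped once hydrogen uptake corresponds to seven equivalents, to spare C2''=C3'' and the C2–O1 bond.

## Compound list

1 | 3-fluoro-5-methoxybenzaldehyde | COc1cc(F)cc(C=O)c1 | starting material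
2 | 2-(3-fluoro-5-methoxyphenyl)-5,5-dimethyl-1,3-dioxane | COc1cc(F)cc(C2OCC(C)(C)CO2)c1 | intermediate
3 | 3,5-dimethoxyphenol | COc1cc(O)cc(OC)c1 | starting material
4 | 1,3-dimethoxy-5-(methoxymethoxy)benzene | COCOc1cc(OC)cc(OC)c1 | intermediate
5 | [2,4-dimethoxy-6-(methoxymethoxy)phenyl]lithium | [Li]c1c(OC)cc(OC)cc1OCOC | intermediate
6 | [4-(5,5-dimethyl-1,3-dioxan-2-yl)-2-fluoro-6-methoxyphenyl]lithium | [Li]c1c(F)cc(C2OCC(C)(C)CO2)cc1OC | intermediate
7 | 5-(5,5-dimethyl-1,3-dioxan-2-yl)-3-methoxy-1,2-didehydrobenzene | COC1=CC(C2OCC(C)(C)CO2)=CC#C1 | intermediate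
8 | {4-(5,5-dimethyl-1,3-dioxan-2-yl)-2-[2,4-dimethoxy-6-(methoxymethoxy)phenyl]-6-methoxyphenyl}lithium | [Li]c1c(OC)cc(C2OCC(C)(C)CO2)cc1-c1c(OC)cc(OC)cc1OCOC | intermediate
9 | dimethyl {4-(5,5-dimethyl-1,3-dioxan-2-yl)-2-[2,4-dimethoxy-6-(methoxymethoxy)phenyl]-6-methoxyphenyl}boronate | COB(OC)c1c(OC)cc(C2OCC(C)(C)CO2)cc1-c1c(OC)cc(OC)cc1OCOC | intermediate
10 | 2-[3-(2,4-dimethoxy-6-(methoxymethoxy)phenyl)-4-hydroxy-5-methoxyphenyl]-5,5-dimethyl-1,3-dioxane | COc1cc(C2OCC(C)(C)CO2)cc(-c2c(OC)cc(OC)cc2OCOC)c1O | intermediate
11 | 2-[3-(2,4-dimethoxy-6-(methoxymethoxy)phenyl)-4,5-dimethoxyphenyl]-5,5-dimethyl-1,3-dioxane | COc1cc(C2OCC(C)(C)CO2)cc(-c2c(OC)cc(OC)cc2OCOC)c1OC | intermediate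
12 | 1-ethynyl-4-methoxybenzene | C#Cc1ccc(OC)cc1 | starting material
13 | [(4-methoxyphenyl)ethynyl]lithium | [Li]C#Cc1ccc(OC)cc1 | intermediate
14 | N-methoxy-3-(4-methoxyphenyl)-N-methylprop-2-ynamide | COc1ccc(C#CC(=O)N(C)OC)cc1 | intermediate
15 | {3-[5-(5,5-dimethyl-1,3-dioxan-2-yl)-2,3-dimethoxyphenyl]-4,6-dimethoxy-2-(methoxymethoxy)phenyl}lithium | [Li]c1c(OC)cc(OC)c(-c2cc(C3OCC(C)(C)CO3)cc(OC)c2OC)c1OCOC | intermediate
16 | 1-{3-[5-(5,5-dimethyl-1,3-dioxan-2-yl)-2,3-dimethoxyphenyl]-4,6-dimethoxy-2-(methoxymethoxy)phenyl}-3-(4-methoxyphenyl)prop-2-yn-1-one | COc1ccc(C#CC(=O)c2c(OC)cc(OC)c(-c3cc(C4OCC(C)(C)CO4)cc(OC)c3OC)c2OCOC)cc1 | intermediate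
17 | 3-{2-hydroxy-4,6-dimethoxy-3-[3-(4-methoxyphenyl)prop-2-ynoyl]phenyl}-4,5-dimethoxybenzaldehyde | COc1ccc(C#CC(=O)c2c(OC)cc(OC)c(-c3cc(C=O)cc(OC)c3OC)c2O)cc1 | intermediate
18 | 3-[5,7-dimethoxy-2-(4-methoxyphenyl)-4-oxo-4H-chromen-8-yl]-4,5-dimethoxybenzaldehyde | COc1ccc(-c2cc(=O)c3c(OC)cc(OC)c(-c4cc(C=O)cc(OC)c4OC)c3o2)cc1 | intermediate
19 | 3-[5,7-dihydroxy-2-(4-hydroxyphenyl)-4-oxo-4H-chromen-8-yl]-4,5-dihydroxybenzaldehyde | O=Cc1cc(O)c(O)c(-c2c(O)cc(O)c3c(=O)cc(-c4ccc(O)cc4)oc23)c1 | intermediate
20 | 3-{5,7-bis(benzyloxy)-2-[4-(benzyloxy)phenyl]-4-oxo-4H-chromen-8-yl}-4,5-bis(benzyloxy)benzaldehyde | O=Cc1cc(OCc2ccccc2)c(OCc2ccccc2)c(-c2c(OCc3ccccc3)cc(OCc3ccccc3)c3c(=O)cc(-c4ccc(OCc5ccccc5)cc4)oc23)c1 | intermediate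
21 | 1-(2,4,6-trihydroxyphenyl)ethan-1-one | CC(=O)c1c(O)cc(O)cc1O | starting material
22 | 1-[2,4-bis(benzyloxy)-6-hydroxyphenyl]ethan-1-one | CC(=O)c1c(O)cc(OCc2ccccc2)cc1OCc1ccccc1 | intermediate
23 | dilithium phenoxide enolate of 22 | [Li]OC(=C)c1c(O[Li])cc(OCc2ccccc2)cc1OCc1ccccc1 | intermediate
24 | tert-butyl 3-[2,4-bis(benzyloxy)-6-hydroxyphenyl]-3-oxopropanoate | CC(C)(C)OC(=O)CC(=O)c1c(O)cc(OCc2ccccc2)cc1OCc1ccccc1 | intermediate
25 | heptabenzyl alkylidene β-keto ester, E/Z mixture (name as in step 12) | CC(C)(C)OC(=O)C(=Cc1cc(OCc2ccccc2)c(OCc2ccccc2)c(-c2c(OCc3ccccc3)cc(OCc3ccccc3)c3c(=O)cc(-c4ccc(OCc5ccccc5)cc4)oc23)c1)C(=O)c1c(O)cc(OCc2ccccc2)cc1OCc1ccccc1 | intermediate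
26 | tert-butyl (2S)-heptabenzyl-flavanone-3-carboxylate, labile epimers at C3 | O=C1C(C(=O)OC(C)(C)C)[C@@H](c2cc(OCc3ccccc3)c(OCc3ccccc3)c(-c3c(OCc4ccccc4)cc(OCc4ccccc4)c4c(=O)cc(-c5ccc(OCc6ccccc6)cc5)oc34)c2)Oc2cc(OCc3ccccc3)cc(OCc3ccccc3)c21 | intermediate
27 | (2S)-heptabenzyl ether of the target (name as in step 13) | O=C1C[C@@H](c2cc(OCc3ccccc3)c(OCc3ccccc3)c(-c3c(OCc4ccccc4)cc(OCc4ccccc4)c4c(=O)cc(-c5ccc(OCc6ccccc6)cc5)oc34)c2)Oc2cc(OCc3ccccc3)cc(OCc3ccccc3)c21 | intermediate
28 | (2S)-2-{3-[5,7-dihydroxy-2-(4-hydroxyphenyl)-4-oxo-4H-chromen-8-yl]-4,5-dihydroxyphenyl}-5,7-dihydroxy-2,3-dihydro-4H-chromen-4-one | O=C1C[C@@H](c2cc(O)c(O)c(-c3c(O)cc(O)c4c(=O)cc(-c5ccc(O)cc5)oc34)c2)Oc2cc(O)cc(O)c21 | target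

## Step count and least certain steps

Total: 14 steps. Longest linear sequence: 10 steps (1, 3, 4, 6, 7, 8, 9, 12, 13, 14).

**Step 3 (key step).** Several things can go wrong.
- The most likely failure is loss of the C4' carbanion by proton transfer before the borate arrives. The proton could come from any unmetalated 2 or 4, or from THF during the warm phase, and the biaryl would then lack its oxygen.
- The aryne can be captured by 6 or 8 instead of 5, which depends on relative concentrations.
- Metalation of 4 may not be fully site-selective, since the position between the two methoxy groups is also activated.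
- The excess of 5 is borylated and oxidised as well and must be separated from 10.

The fallback makes the biaryl bond by Suzuki–Miyaura coupling and buys in the C4' oxygen. It sets out from 4. Lithiation to 5 as before and quenching with 2-isopropoxy-4,4,5,5-tetramethyl-1,3,2-dioxaborolane gives the pinacol boronate F1. Commercial 3-bromo-4,5-dimethoxybenzaldehyde F2 is converted with 2,2-dimethylpropane-1,3-diol and TsOH into its neopentyl acetal F3. F1 and F3 are coupled with Pd(OAc)2, SPhos and K3PO4 in toluene/water at 90 °C. The route is rejoined at 11, so step 4 is no longer needed.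

**Step 6.** Metalation may go partly to C6'' or C2', may be slow because the MOM group is crowded by ring B, or may be accompanied by attack on the benzylic acetal C–H.

The fallback gives up the second metalation for a phenol-directed Friedel–Crafts acylation on an acid-proof aldehyde mask. It sets out from 11.
- Propane-1,3-dithiol and BF3·OEt2 in CH2Cl2 exchange the acetal for a dithiane and remove the MOM group in one operation, with the thiol outrunning ring D for every cation. This gives the phenol dithiane F4.
- Ac2O and BF3·OEt2 acetylate ortho to the free phenol under chelate control to give the o-hydroxyacetophenone F5.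
- LiN(SiMe3)2 (3 equiv) followed by 4-methoxybenzoyl chloride gives the 1,3-diketone F6.
- Catalytic H2SO4 in AcOH closes ring E to the flavone dithiane F7.
- MeI and CaCO3 in aqueous MeCN release the aldehyde, and the route is rejoined at 18.

**Step 11.** Acylation may take place on the phenoxide or enolate oxygen without moving on to carbon. A second acylation may follow, or the phenoxide may close onto the ester.

The fallback drops the activating ester and accepts a racemic closure with resolution. It sets out from 22 and 20. Claisen–Schmidt condensation (KOH, EtOH/THF, rt) gives the (E)-2'-hydroxychalcone F8. NaOAc in refluxing EtOH closes it to the racemic heptabenzyl flavanone F9. Preparative chromatography on a chiral stationary phase separates 27 from the (2R)-flavanone F10, which is returned to F9 by base-induced ring opening and reclosure. The route is rejoined at 27.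

**Step 13.** Facial selectivity may be poor. The C5 benzyloxy group twists the aroyl group out of conjugation, and the ring B side is far larger than in the usual substrates. An uncatalysed background closure may compete. The hot TsOH phase may also cause partial racemisation through acid-induced opening of ring C, which the C4' benzyloxy group assists.

The fallback replaces asymmetric catalysis by resolution. It sets out from 25. Et3N in toluene closes it to the racemic tert-butyl flavanone-3-carboxylate F11, and TsOH·H2O at 80 °C converts this into F9. Resolution and recycling of F10 then follow as described for step 11. The route is rejoined at 27.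

**Step 14.** The C2''=C3'' bond may be over-reduced, the benzylic C2–O1 bond may undergo hydrogenolysis, or the reaction may stall when partly debenzylated material precipitates.

The fallback is non-reductive. It sets out from 27, which is treated with BCl3 and pentamethylbenzene (as benzyl cation scavenger) in CH2Cl2 at −78 °C. It ends directly at 28 and passes through no new compound.

## Further compounds

F1 | step 3 | 2-[2,4-dimethoxy-6-(methoxymethoxy)phenyl]-4,4,5,5-tetramethyl-1,3,2-dioxaborolane | COCOc1cc(OC)cc(OC)c1B1OC(C)(C)C(C)(C)O1
F2 | step 3 | 3-bromo-4,5-dimethoxybenzaldehyde | COc1cc(C=O)cc(Br)c1OC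
F3 | step 3 | 2-(3-bromo-4,5-dimethoxyphenyl)-5,5-dimethyl-1,3-dioxane | COc1cc(C2OCC(C)(C)CO2)cc(Br)c1OC
F4 | step 6 | 2-[5-(1,3-dithian-2-yl)-2,3-dimethoxyphenyl]-3,5-dimethoxyphenol | COc1cc(C2SCCCS2)cc(-c2c(OC)cc(OC)cc2O)c1OC
F5 | step 6 | 1-{3-[5-(1,3-dithian-2-yl)-2,3-dimethoxyphenyl]-2-hydroxy-4,6-dimethoxyphenyl}ethan-1-one | CC(=O)c1c(OC)cc(OC)c(-c2cc(C3SCCCS3)cc(OC)c2OC)c1O
F6 | step 6 | 1-{3-[5-(1,3-dithian-2-yl)-2,3-dimethoxyphenyl]-2-hydroxy-4,6-dimethoxyphenyl}-3-(4-methoxyphenyl)propane-1,3-dione | COc1ccc(C(=O)CC(=O)c2c(OC)cc(OC)c(-c3cc(C4SCCCS4)cc(OC)c3OC)c2O)cc1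
F7 | step 6 | 8-[5-(1,3-dithian-2-yl)-2,3-dimethoxyphenyl]-5,7-dimethoxy-2-(4-methoxyphenyl)-4H-chromen-4-one | COc1ccc(-c2cc(=O)c3c(OC)cc(OC)c(-c4cc(C5SCCCS5)cc(OC)c4OC)c3o2)cc1
F8 | step 11 | (E)-1-[2,4-bis(benzyloxy)-6-hydroxyphenyl]-3-(3-{5,7-bis(benzyloxy)-2-[4-(benzyloxy)phenyl]-4-oxo-4H-chromen-8-yl}-4,5-bis(benzyloxy)phenyl)prop-2-en-1-one | O=C(/C=C/c1cc(OCc2ccccc2)c(OCc2ccccc2)c(-c2c(OCc3ccccc3)cc(OCc3ccccc3)c3c(=O)cc(-c4ccc(OCc5ccccc5)cc4)oc23)c1)c1c(O)cc(OCc2ccccc2)cc1OCc1ccccc1
F9 | step 11 | racemic heptabenzyl flavanone (racemate of 27) | O=C1CC(c2cc(OCc3ccccc3)c(OCc3ccccc3)c(-c3c(OCc4ccccc4)cc(OCc4ccccc4)c4c(=O)cc(-c5ccc(OCc6ccccc6)cc5)oc34)c2)Oc2cc(OCc3ccccc3)cc(OCc3ccccc3)c21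
F10 | step 11 | (2R)-heptabenzyl flavanone (enantiomer of 27) | O=C1C[C@H](c2cc(OCc3ccccc3)c(OCc3ccccc3)c(-c3c(OCc4ccccc4)cc(OCc4ccccc4)c4c(=O)cc(-c5ccc(OCc6ccccc6)cc5)oc34)c2)Oc2cc(OCc3ccccc3)cc(OCc3ccccc3)c21
F11 | step 13 | racemic tert-butyl heptabenzyl-flavanone-3-carboxylate (racemate of 26) | O=C1C(C(=O)OC(C)(C)C)C(c2cc(OCc3ccccc3)c(OCc3ccccc3)c(-c3c(OCc4ccccc4)cc(OCc4ccccc4)c4c(=O)cc(-c5ccc(OCc6ccccc6)cc5)oc34)c2)Oc2cc(OCc3ccccc3)cc(OCc3ccccc3)c21
F0 | step 14 | none | none
A1 | alternative 1 | tert-butyl 4-(5-bromo-2,3-dibenzyloxyphenyl)-4-[6-(4-benzyloxyphenyl)-4-oxo-4H-pyran-2-yl]-3-oxobutanoate | CC(C)(C)OC(=O)CC(=O)C(c1cc(Br)cc(OCc2ccccc2)c1OCc1ccccc1)c1cc(=O)cc(-c2ccc(OCc3ccccc3)cc2)o1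
A2 | alternative 1 | 8-(5-bromo-2,3-dibenzyloxyphenyl)-5,7-dihydroxy-4'-benzyloxyflavone | Oc1cc(O)c2c(=O)cc(-c3ccc(OCc4ccccc4)cc3)oc2c1-c1cc(Br)cc(OCc2ccccc2)c1OCc1ccccc1
A3 | alternative 2 | hepta-MOM alkylidene β-keto ester, E/Z mixture | CC(C)(C)OC(=O)C(=Cc1cc(OCOC)c(OCOC)c(-c2c(OCOC)cc(OCOC)c3c(=O)cc(-c4ccc(OCOC)cc4)oc23)c1)C(=O)c1c(O)cc(OCOC)cc1OCOC
A4 | alternative 2 | tert-butyl (2S)-hepta-MOM-flavanone-3-carboxylate, labile epimers at C3 | O=C1C(C(=O)OC(C)(C)C)[C@@H](c2cc(OCOC)c(OCOC)c(-c3c(OCOC)cc(OCOC)c4c(=O)cc(-c5ccc(OCOC)cc5)oc34)c2)Oc2cc(OCOC)cc(OCOC)c21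
A5 | alternative 3 | {[2,3-bis(benzyloxy)-5-(1,3-dioxolan-2-yl)phenyl]ethynyloxy}tri(propan-2-yl)silane | CC(C)[Si](OC#Cc1cc(C2OCCO2)cc(OCc2ccccc2)c1OCc1ccccc1)(C(C)C)C(C)C
A6 | alternative 3 | 3-(benzyloxy)cyclobut-2-en-1-one | O=C1C=C(OCc2ccccc2)C1
A7 | alternative 3 | 5-(benzyloxy)-2-[2,3-bis(benzyloxy)-5-(1,3-dioxolan-2-yl)phenyl]-3-[tri(propan-2-yl)silyloxy]phenol | Oc1cc(OCc2ccccc2)cc(O[Si](C(C)C)(C(C)C)C(C)C)c1-c1cc(C2OCCO2)cc(OCc2ccccc2)c1OCc1ccccc1
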